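Saturday's flask is the one run so far, and its first hour is the easy step.

| flask | J | G | Q | remark | time |
|---|---|---|---|---|---|
| Saturday's | 0.058 M | 1.2 equiv | 0.0117 M | run made earlier |  |
| winter | 0.039 M | 1.20 equiv | 0.0117 M |  | 25 h |
| autumn | 0.039 M | 2.40 equiv | 0.0117 M |  | 25 h |
| dawn | 0.039 M | 4.80 equiv | 0.0117 M |  | 25 h |
Saturday's run (percent of the J charged)

| time / h | J / % | E / % |
|---|---|---|
| 0.417 | 95 | 5 |
| 0.667 | 92 | 10 |
| 1.00 | 87 | 9 |
| 1.33 | 87 | 16 |
| 2.00 | 81 | 18 |
| 3.00 | 76 | 21 |
| 5.00 | 70 | 31 |

(each reading ± 1.5 percentage points)
- a reading or a percentage of E counts all its forms, free or not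
1. part of the J that has reacted at the end, winter
2. part of the J that has reacted at the end, autumn
3. part of the J that has reacted at the end, dawn
4. what raising the equivalents of G from its lowest to its highest value here does to the part of the J that has reacted (changes below 5 percentage points count as none) (it rises / it falls / no change)

After 1.00 h of Saturday's run, 87 % of J stands, which gives an apparent first-order constant of 0.139 h⁻¹ for that first hour. Between 3.00 h and 5.00 h the same constant reads 0.0411 h⁻¹. If the constant follows free G, as a step J + G implies, then free G in that middle stretch is 29.5 % of its first-hour level. On the simplification of this reckoning that the first-hour level equals the charge of 1.2 equiv, 0.846 equivalents have gone while J has reacted only 27.0 %.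

G is leaving faster than J alone asks. This reckoning guesses that Q takes G one for one, which is 0.202 equivalents in Saturday's flask, a guess that one run cannot test. What remains is the G bill, the equivalents of G lost per J reacted once Q is paid for: 2.39, a reading with the scatter of its readings.

The reach of a flask is then its charge of G, less Q, divided by the bill. In winter the first-hour constant, on the same simplification, gives J a half-life of 7.40 h at charged G, shorter than the 25 h allowed, so there is time to approach the reach of 37.7 %. Autumn's reach is 88.0 %, and dawn's is 189 %, beyond the whole charge of J, so dawn's J can finish.

The forecast gave 55 %, 74 % and 90 %, with the answer it rises, on the ground that “something is also suppressing the rate”. This reckoning stands lower in winter and higher in autumn.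

The flasks give 43.3 %, 82.2 % and 99.6 %, and the answer is it rises, by 56 percentage points. The main reason for that rise is the difference in equivalents of G: dawn gives 99.6 %, and with winter's equivalents the figure is 43.3 %.

    G + Z ⇌ L, settled at all times (K = 2200 L mol⁻¹)
    J + G → Z + E (k = 0.0333 L mol⁻¹ min⁻¹)
    D ⇌ E, rate k3*(cs3 - [E]) while solid is left; crystals form when [E] > cs3 (solubility = 17.0 mM, k = 0.0337 min⁻¹)
    G + Q → X (k = 0.824 L mol⁻¹ min⁻¹)

Winter's J reacts to 43.3 %, against a reach of 37.7 %, with 7.1 % of G free at the end. Each reacted J releases a Z that holds a further G as L, and the reading comes early: without that binding winter gives 61.6 %, and read ten times later it gives 60.8 %. The neighbour of autumn charged with 0.098 M of J carries Q at 0.119 equiv, so its reach is 95.6 %, and it gives 96.1 %.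

The data come from a simulation for an exercise, and the scatter is random.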